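3 questions are put to the 2 flasks red and grey, and 2 earlier runs stand behind them.

| flask | starting material | partner | catalyst | temperature | remark | time |
|---|---|---|---|---|---|---|
| Wednesday's | 1.1 M | 2 M | 55 mM | 75 °C | run made earlier |  |
| Thursday's | 1.1 M | 2 M | 55 mM | 95 °C | run made earlier |  |
| red | 1.1 M | 1.43 M | 55 mM | 110 °C |  | 1.0 h |
| grey | 1.1 M | 1.43 M | 55 mM | 80 °C |  | 1.0 h |

Wednesday's run (percent of the starting material charged)

| time / h | target / % | uncatalysed product / % |
|---|---|---|
| 0.500 | 48 | 16 |
| 1.00 | 61 | 20 |
| 2.50 | 74 | 21 |
| 6.00 | 76 | 25 |

Thursday's run (percent of the starting material charged)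

| time / min | target / % | uncatalysed product / % |
|---|---|---|
| 10.0 | 46 | 27 |
| 25.0 | 61 | 30 |
| 50.0 | 69 | 35 |
| 120 | 71 | 34 |

(scatter of a reading: 1.5 percentage points)

- the flask with the highest share of target in all that became target or uncatalysed product ("all alike" if they lie within 1.5 percentage points) (red / grey / all alike)
- share of target in all that became target or uncatalysed product, red
- share of target in all that became target or uncatalysed product, grey



1. The runs seem to disagree. Thursday's run, the hotter, holds 46% target after 10.0 min, while Wednesday's run holds 48% only after 0.500 h. Yet Thursday's run ends lower, at 71% against 76%.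

2. We divide the target made by the uncatalysed product made; this ratio of accumulated amounts is the quotient of the two rates averaged over the run, and we do not take that quotient as constant. In Wednesday's run it is 3.00 at the first reading and 3.04 at the last, while the target climbs.

3. We read it where the target stands highest: 3.04 in Wednesday's run and 2.09 in Thursday's. Both paths speed up with heat, but by this reading the uncatalysed path has about 20.0 kJ mol⁻¹ more activation energy. That clears up the puzzle.

4. We assume that partner enters both rates alike and cancels; both runs used 2 M, so they cannot test this. Our reckoning gives grey, at 80 °C, 2.76, its selectivity factor, the target made per uncatalysed product. That is a share of 73.4%. Red, at 110 °C, beyond both runs, gets 1.62, a share of 61.8%, so grey stands higher.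

5. The forecast says grey, with 60% for red and 75% for grey, since “the share barely changes with time”; its red figure lies below ours and its grey figure above.

6. The flasks give grey, with 60.6% for red and 72.8% for grey. Changing only the partner from Wednesday's run to grey's charge leaves the share at 75.4%, against 75.5% before. Grey still holds 21.7% of its starting material at 1.00 h. Split by the factor 2.76, that rest adds 15.9% to the 57.0% of target, making 72.9%; at 10.0 h grey holds 73.4%.

    starting material + partner + catalyst → target + catalyst, rate k1*[starting material]*[partner]*[catalyst]/(1 + ([starting material]/sat1)) (3.20 M, k = 0.474 M⁻² min⁻¹, Ea = 71.0 kJ mol⁻¹)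
    starting material + partner → uncatalysed product (k = 0.00806 M⁻¹ min⁻¹, Ea = 93.0 kJ mol⁻¹)
    (constants at 80 °C)

7. A neighbour of grey has 0.14 M of catalyst instead of 55 mM. The catalysed rate is proportional to catalyst and the other rate contains none, so the factor becomes 7.02, a share of 87.5%. The computed share is 87.4%.

The numbers in the tables are simulated from invented constants; noise was put on by code.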